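**Retrosynthetic overview**

1. 27 ⇐ 26 (exo, hydroxyl-directed epoxidation of C2=C3) ⇐ 23 (N-acylation) ⇐ 18 (C2 ketone → C2=C3 through its enol triflate): the endgame only trims a bicyclo[3.3.1]nonane-2,9-dione.
2. 18 ⇐ 16: ring A is closed last by a base-free SmI2 Reformatsky-type aldol (C5–C6); the L-aspartate-derived C7 decides which of two equivalent ketone arms of a mirror-symmetric ring B reacts, and this fixes C1 and C5.
3. 12 ⇐ 8 + HC(OMe)3: ring B is closed first by a one-carbon [5+1] stitching of a bis(1-ethoxyvinyl) carbinol; C5–C4 forms first, C4–C3 is the ring-closing bond, and the orthoformate carbon brings the 4-OMe.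
4. Enabling feature: in ring B (C1–C2–C3–C4–C5–C9) the carbinol C1 and the methoxy carbon C4 lie 1,4 on a latent mirror plane, and C9(=O)–C5 and C2(–O)–C3 are two identical acetyl-level two-carbon units on C1; 8 comes from double addition of 1-ethoxyvinyllithium to the side-chain ester of L-aspartate.
5. Ring order: ring B (step 4), ring A (step 8), oxirane (step 14).

Key step: step 4

Remark on numbering: bicyclic compounds are numbered as bicyclo[3.3.1]nonanes, C1 = O-bearing bridgehead, C2 and C3 = oxirane carbons (C2 next to C1), C4 = CH–OMe, C5 = bridgehead CH, C6 = CH–OH, C7 = CH–N, C8 = CH2, C9 = bridging C=O; ring A = C1, C5, C6, C7, C8, C9; ring B = C1, C2, C3, C4, C5, C9; the monocyclic diketones are numbered C1 (quaternary), C2/C6 (C=O), C3/C5 (CH2), C4 (CH–OMe).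
Assumption: step 4 is carried forward with the cis isomer of 12 (OSi and OMe on the same face); the two diastereomers are assumed to be separable.

**Route**

Step 1
Reactants: 1 N-Boc-L-aspartic acid 4-methyl ester
Product: 3 methyl (3S)-3-[(tert-butoxycarbonyl)amino]-4-hydroxybutanoate, via mixed carbonic anhydride 2 (not isolated)
Conditions: i-BuOCOCl, N-methylmorpholine, THF, −15 °C; then NaBH4, H2O, 0 °C
Reagents that add atoms: none
Why: Chemoselective reduction of the free α-carboxyl group through its mixed carbonic anhydride with NaBH4 should leave the methyl ester and the carbamate untouched, and the C7 stereocentre, taken from L-aspartic acid, is not involved.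

Step 2
Reactants: 3 methyl (3S)-3-[(tert-butoxycarbonyl)amino]-4-hydroxybutanoate
Product: 4 tert-butyl (4S)-4-(2-methoxy-2-oxoethyl)-2,2-dimethyl-1,3-oxazolidine-3-carboxylate
Conditions: 2,2-dimethoxypropane, BF3·OEt2 (cat.), acetone, rt
Reagents that add atoms: 2,2-dimethoxypropane, COC(C)(C)OC
Why: Acid-catalysed N,O-acetalization ties N–H and O–H into the oxazolidine so that no acidic proton interferes with the organolithium step.

Step 3
Reactants: 4 tert-butyl (4S)-4-(2-methoxy-2-oxoethyl)-2,2-dimethyl-1,3-oxazolidine-3-carboxylate; 5 ethyl vinyl ether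
Product: 8 tert-butyl (4S)-4-{2-[(tert-butyldimethylsilyl)oxy]-3-ethoxy-2-(1-ethoxyethenyl)but-3-en-1-yl}-2,2-dimethyl-1,3-oxazolidine-3-carboxylate, via 1-ethoxyvinyllithium 6 (not isolated), via lithium alkoxide 7 (not isolated)
Conditions: 5, t-BuLi, THF, −78 → 0 °C; add 4, −78 → −20 °C; then t-BuMe2SiOTf, −78 → 0 °C
Reagents that add atoms: tert-butyldimethylsilyl trifluoromethanesulfonate, CC(C)(C)[Si](C)(C)OC(F)(F)F replaced by the correct formula CC(C)(C)[Si](C)(C)OS(=O)(=O)C(F)(F)F
Why: Double 1,2-addition of the acyl-anion equivalent 1-ethoxyvinyllithium to the ester should give a tertiary alkoxide carrying two identical enol ether arms, which is silylated in the same flask; no stereocentre is created because the arms are identical.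

Step 4
Reactants: 8 tert-butyl (4S)-4-{2-[(tert-butyldimethylsilyl)oxy]-3-ethoxy-2-(1-ethoxyethenyl)but-3-en-1-yl}-2,2-dimethyl-1,3-oxazolidine-3-carboxylate; 9 trimethyl orthoformate
Product: 12 tert-butyl (4S)-4-({cis-1-[(tert-butyldimethylsilyl)oxy]-4-methoxy-2,6-dioxocyclohexyl}methyl)-2,2-dimethyl-1,3-oxazolidine-3-carboxylate, via open-chain ketal acetal 10 (not isolated), via cyclic bis(ketal) 11 (not isolated)
Conditions: 9 (1.05 equiv, slow addition), BF3·OEt2 (0.2 equiv), CH2Cl2 (high dilution), −78 °C; Et3N; then pyridinium p-toluenesulfonate (cat.), acetone/H2O, rt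
Reagents that add atoms: water, O
Why: Proposed new method: BF3 ionizes HC(OMe)3 to the dimethoxycarbenium ion, which is attacked by the terminal CH2 of one 1-ethoxyvinyl arm (C5–C4 bond, the resulting C9 oxocarbenium being capped by methoxide as the mixed ketal 10); ionization of the new CH(OMe)2 group then gives an O-methyl oxocarbenium at C4 that is trapped by the CH2 of the second arm, so that the C4–C3 bond closes ring B and the orthoformate carbon arrives carrying the future 4-OMe (11), and mild hydrolysis unmasks both ketones. The closest known reaction types are the Lewis-acid addition of orthoformates and acetals to alkyl enol ethers (Müller–Cunradi–Pieroh reaction) and intramolecular acetal–enol ether (Mukaiyama/Prins-type) cyclizations; what is new is their union into a one-carbon [5+1] stitching of a 1,1-bis(alkoxyvinyl) carbinol. Ring B closes through a six-membered chair-like cation–olefin closure that is endo with respect to the enol ether π-bond and exo with respect to the oxocarbenium C=O. The only new stereo-element is the cis/trans relation of C1 and C4 (neither is a chirality centre yet, because the two arms are still equivalent): a chair with the silyloxy group axial (small A value, anti to the axial ketal oxygen) and with the branched CH2 chain and the oxocarbenium OMe equatorial should favour the needed cis isomer, and this preference is the least certain point of the step. The step needs chemoselectivity for ring closure over capture of the second arm by another orthoformate-derived cation, which the six-membered intramolecular closure, the slow addition of 9 and high dilution should secure. The silyl ether on C1 keeps the tertiary oxygen from trapping the C4 cation.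

Step 5
Reactants: 12 tert-butyl (4S)-4-({cis-1-[(tert-butyldimethylsilyl)oxy]-4-methoxy-2,6-dioxocyclohexyl}methyl)-2,2-dimethyl-1,3-oxazolidine-3-carboxylate
Product: 14 tert-butyl (4S)-4-({3,5-dibromo-cis-1-[(tert-butyldimethylsilyl)oxy]-4-methoxy-2,6-dioxocyclohexyl}methyl)-2,2-dimethyl-1,3-oxazolidine-3-carboxylate (epimer mixture at the two CHBr carbons), via bis(trimethylsilyl enol ether) 13 (not isolated)
Conditions: LiN(SiMe3)2 (2.3 equiv), Me3SiCl (in situ), THF, −78 °C; then N-bromosuccinimide (2.1 equiv), −78 → −40 °C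
Reagents that add atoms: N-bromosuccinimide, O=C1CCC(=O)N1Br
Why: Kinetic bis-enolization with internal silyl quench followed by electrophilic bromination of each silyl enol ether should place one bromine on each α-CH2, giving a storable precursor of both ketone enolates; the CHBr configurations are irrelevant because both carbons become enolates in step 8.

Step 6
Reactants: 14 the dibromo diketone oxazolidine
Product: 15 tert-butyl N-[(2S)-1-{3,5-dibromo-cis-1-[(tert-butyldimethylsilyl)oxy]-4-methoxy-2,6-dioxocyclohexyl}-3-hydroxypropan-2-yl]carbamate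
Conditions: p-TsOH·H2O (cat.), MeOH, 0 °C → rt
Reagents that add atoms: none
Why: Acid-catalysed transacetalization should release the N-Boc amino alcohol while the Boc group, the hindered tertiary silyl ether and the α-bromo ketones survive.

Step 7
Reactants: 15 the N-Boc amino alcohol
Product: 16 tert-butyl N-[(2S)-1-{3,5-dibromo-cis-1-[(tert-butyldimethylsilyl)oxy]-4-methoxy-2,6-dioxocyclohexyl}-3-oxopropan-2-yl]carbamate
Conditions: Dess–Martin periodinane, CH2Cl2, 0 °C → rt; used crude at once
Reagents that add atoms: none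
Why: Dess–Martin oxidation of the primary alcohol under non-basic conditions should give the N-Boc α-amino aldehyde without epimerization at C7.

Step 8
Reactants: 16 the dibromo keto aldehyde
Product: 18 tert-butyl N-{1-[(tert-butyldimethylsilyl)oxy]-6-hydroxy-4-methoxy-2,9-dioxobicyclo[3.3.1]nonan-7-yl}carbamate (4-OMe and 6-OH axial on their rings, 7-NHBoc equatorial; C1, C4, C5, C6, C7 as in 27), via bis(diiodosamarium enolate) 17 (not isolated)
Conditions: SmI2 (4.2 equiv), THF, −78 °C; aq. NH4Cl
Reagents that add atoms: none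
Why: In this intramolecular samarium Reformatsky-type aldol, two-electron reduction of each C–Br bond by divalent samarium gives both trivalent-samarium enolates without base (so the α-amino aldehyde is not epimerized); only the enolate on the arm that lets the C7 carbamate sit equatorial on the new ring A can reach the aldehyde (this choice fixes C1 and C5, the other arm would force the carbamate into the endo position), and a closed chelated transition state with the aldehyde oxygen bound to the enolate samarium places the 6-OH axial, while the other enolate is simply protonated on work-up.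

Step 9
Reactants: 18 the bicyclic aldol
Product: 19 tert-butyl N-{1-[(tert-butyldimethylsilyl)oxy]-4-methoxy-2,9-dioxo-6-[(triethylsilyl)oxy]bicyclo[3.3.1]nonan-7-yl}carbamate
Conditions: Et3SiOTf, 2,6-lutidine, CH2Cl2, −78 °C
Reagents that add atoms: triethylsilyl trifluoromethanesulfonate, CC[Si](CC)(CC)OS(=O)(=O)C(F)(F)F
Why: Silylation of the secondary 6-OH blocks retro-aldol opening and O-triflation in the next, strongly basic step.

Step 10
Reactants: 19 the 6-O-triethylsilyl diketone
Product: 21 C2 enol triflate of 19 (C2=C3; 7-carbamoyl-1-silyloxy-4-methoxy-9-oxo-6-silyloxybicyclo[3.3.1]non-2-en-2-yl trifluoromethanesulfonate), via dilithio enolate 20 (not isolated)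
Conditions: LiN(SiMe3)2 (2.2 equiv), THF, −78 °C; then N-(5-chloropyridin-2-yl)bis(trifluoromethanesulfonimide) (Comins' reagent), −78 °C
Reagents that add atoms: N-(5-chloropyridin-2-yl)bis(trifluoromethanesulfonimide), O=S(=O)(N(c1ccc(Cl)cn1)S(=O)(=O)C(F)(F)F)C(F)(F)F
Why: After the first equivalent of base is consumed by the carbamate N–H, kinetic deprotonation can occur only at C3 (C1 is quaternary and the C9 ketone has only the C5 bridgehead hydrogen, protected by Bredt's rule), and O-triflation of the lithium enolate at −78 °C should outrun β-elimination of the 4-OMe.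

Step 11
Reactants: 21 the C2 enol triflate
Product: 22 tert-butyl N-{1-[(tert-butyldimethylsilyl)oxy]-4-methoxy-9-oxo-6-[(triethylsilyl)oxy]bicyclo[3.3.1]non-2-en-7-yl}carbamate
Conditions: Pd(OAc)2 (5 mol %), PPh3 (10 mol %), HCO2H, n-Bu3N, DMF, 60 °C
Reagents that add atoms: none
Why: Palladium-catalysed formate reduction of the enol triflate (oxidative addition to zerovalent palladium, formate exchange, decarboxylation, reductive elimination) should give the C2=C3 alkene without touching the ketone or the allylic methyl ether.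

Step 12
Reactants: 22 the protected bicyclic alkene
Product: 23 tert-butyl N-(1,6-dihydroxy-4-methoxy-9-oxobicyclo[3.3.1]non-2-en-7-yl)carbamate
Conditions: HF (48 % aq.), MeCN, 0 °C → rt
Reagents that add atoms: none
Why: Fluoride-driven cleavage should remove both the secondary triethylsilyl and the tertiary tert-butyldimethylsilyl ether under conditions that do not open a β-hydroxy ketone by retro-aldol and leave the Boc group in place.

Step 13
Reactants: 23 the N-Boc diol; 24 (2E)-dodec-2-enoic acid
Product: 26 (2E)-N-(1,6-dihydroxy-4-methoxy-9-oxobicyclo[3.3.1]non-2-en-7-yl)dodec-2-enamide, via ammonium trifluoroacetate 25 (not isolated)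
Conditions: CF3CO2H, CH2Cl2, 0 °C; concentrate; then 24, EDC·HCl, HOBt, i-Pr2NEt, CH2Cl2, 0 °C → rt
Reagents that add atoms: none
Why: Acidolysis of the Boc group followed by carbodiimide coupling should acylate the primary amine selectively over the hindered secondary and tertiary hydroxyl groups, the E geometry being carried in from 24.

Step 14
Reactants: 26 the dienamide diol
Product: 27 (2E)-N-[(1S,2S,3S,4S,5S,6R,7S)-2,3-epoxy-1,6-dihydroxy-4-methoxy-9-oxobicyclo[3.3.1]nonan-7-yl]dodec-2-enamide
Conditions: m-CPBA, CH2Cl2/aq. Na2HPO4–NaH2PO4 buffer (pH 7), 0 °C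
Reagents that add atoms: 3-chloroperoxybenzoic acid, OOC(=O)c1cccc(Cl)c1
Why: Peracid (Prilezhaev) epoxidation should occur on the convex exo face of the bicyclo[3.3.1]non-2-ene, which is also the face of the hydrogen-bond-donating C1–OH, setting C2 and C3 with the oxirane cis to 1-OH and 4-OMe; the endo face is blocked by C7 of ring A and the electron-poor enamide alkene should not react.

**Compound list**

1 | N-Boc-L-aspartic acid 4-methyl ester | CC(C)(C)OC(=O)N[C@@H](CC(=O)OC)C(=O)O | starting material
2 | mixed isobutyl carbonic anhydride of 1 | CC(C)(C)OC(=O)N[C@@H](CC(=O)OC)C(=O)OC(=O)OCC(C)C | intermediate (not isolated)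
3 | methyl (3S)-3-[(tert-butoxycarbonyl)amino]-4-hydroxybutanoate | CC(C)(C)OC(=O)N[C@@H](CC(=O)OC)CO | intermediate
4 | tert-butyl (4S)-4-(2-methoxy-2-oxoethyl)-2,2-dimethyl-1,3-oxazolidine-3-carboxylate | CC(C)(C)OC(=O)N1[C@@H](CC(=O)OC)COC1(C)C | intermediate
5 | ethyl vinyl ether | C=COCC | starting material
6 | 1-ethoxyvinyllithium | [Li]C(=C)OCC | intermediate (not isolated)
7 | lithium alkoxide of the double adduct | CC(C)(C)OC(=O)N1[C@@H](CC([O-])(C(=C)OCC)C(=C)OCC)COC1(C)C.[Li+] | intermediate (not isolated)
8 | tert-butyl (4S)-4-{2-[(tert-butyldimethylsilyl)oxy]-3-ethoxy-2-(1-ethoxyethenyl)but-3-en-1-yl}-2,2-dimethyl-1,3-oxazolidine-3-carboxylate | CC(C)(C)OC(=O)N1[C@@H](CC(O[Si](C)(C)C(C)(C)C)(C(=C)OCC)C(=C)OCC)COC1(C)C | intermediate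
9 | trimethyl orthoformate | COC(OC)OC | starting material
10 | open-chain mono-adduct (one arm converted to C(OEt)(OMe)CH2CH(OMe)2; diastereomer mixture) | CC(C)(C)OC(=O)N1[C@@H](CC(O[Si](C)(C)C(C)(C)C)(C(=C)OCC)C(OC)(OCC)CC(OC)OC)COC1(C)C | intermediate (not isolated)
11 | cyclic bis(ethyl methyl ketal) of 12 (diastereomer mixture) | CC(C)(C)OC(=O)N1[C@@H](CC2(O[Si](C)(C)C(C)(C)C)C(OC)(OCC)CC(OC)CC2(OC)OCC)COC1(C)C | intermediate (not isolated)
12 | tert-butyl (4S)-4-({cis-1-[(tert-butyldimethylsilyl)oxy]-4-methoxy-2,6-dioxocyclohexyl}methyl)-2,2-dimethyl-1,3-oxazolidine-3-carboxylate | CC(C)(C)OC(=O)N1[C@@H](C[C@@]2(O[Si](C)(C)C(C)(C)C)C(=O)C[C@H](OC)CC2=O)COC1(C)C | intermediate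
13 | bis(trimethylsilyl enol ether) of 12 | CC(C)(C)OC(=O)N1[C@@H](C[C@@]2(O[Si](C)(C)C(C)(C)C)C(O[Si](C)(C)C)=C[C@H](OC)C=C2O[Si](C)(C)C)COC1(C)C | intermediate (not isolated)
14 | 3,5-dibromo derivative of 12 (epimer mixture at CHBr) | CC(C)(C)OC(=O)N1[C@@H](C[C@@]2(O[Si](C)(C)C(C)(C)C)C(=O)C(Br)[C@H](OC)C(Br)C2=O)COC1(C)C | intermediate
15 | tert-butyl N-[(2S)-1-{3,5-dibromo-cis-1-[(tert-butyldimethylsilyl)oxy]-4-methoxy-2,6-dioxocyclohexyl}-3-hydroxypropan-2-yl]carbamate | CC(C)(C)OC(=O)N[C@@H](C[C@@]1(O[Si](C)(C)C(C)(C)C)C(=O)C(Br)[C@H](OC)C(Br)C1=O)CO | intermediate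
16 | tert-butyl N-[(2S)-1-{3,5-dibromo-cis-1-[(tert-butyldimethylsilyl)oxy]-4-methoxy-2,6-dioxocyclohexyl}-3-oxopropan-2-yl]carbamate | CC(C)(C)OC(=O)N[C@@H](C[C@@]1(O[Si](C)(C)C(C)(C)C)C(=O)C(Br)[C@H](OC)C(Br)C1=O)C=O | intermediate
17 | bis(diiodosamarium enolate) of debrominated 16 | CC(C)(C)OC(=O)N[C@@H](C[C@@]1(O[Si](C)(C)C(C)(C)C)C(O[Sm](I)I)=C[C@H](OC)C=C1O[Sm](I)I)C=O | intermediate (not isolated)
18 | tert-butyl N-{1-[(tert-butyldimethylsilyl)oxy]-6-hydroxy-4-methoxy-2,9-dioxobicyclo[3.3.1]nonan-7-yl}carbamate (stereocentres as in 27) | CC(C)(C)OC(=O)N[C@H]1C[C@@]2(O[Si](C)(C)C(C)(C)C)C(=O)[C@@H]([C@H]1O)[C@H](OC)CC2=O | intermediate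
19 | 6-O-triethylsilyl ether of 18 | CC(C)(C)OC(=O)N[C@H]1C[C@@]2(O[Si](C)(C)C(C)(C)C)C(=O)[C@@H]([C@H]1O[Si](CC)(CC)CC)[C@H](OC)CC2=O | intermediate
20 | dilithio species of 19 (N-lithiocarbamate, C2–C3 lithium enolate) | CC(C)(C)OC(=O)[N-][C@H]1C[C@@]2(O[Si](C)(C)C(C)(C)C)C(=O)[C@@H]([C@H]1O[Si](CC)(CC)CC)[C@H](OC)C=C2[O-].[Li+].[Li+] | intermediate (not isolated)
21 | C2 enol triflate of 19 | CC(C)(C)OC(=O)N[C@H]1C[C@@]2(O[Si](C)(C)C(C)(C)C)C(=O)[C@@H]([C@H]1O[Si](CC)(CC)CC)[C@H](OC)C=C2OS(=O)(=O)C(F)(F)F | intermediate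
22 | tert-butyl N-{1-[(tert-butyldimethylsilyl)oxy]-4-methoxy-9-oxo-6-[(triethylsilyl)oxy]bicyclo[3.3.1]non-2-en-7-yl}carbamate | CC(C)(C)OC(=O)N[C@H]1C[C@@]2(O[Si](C)(C)C(C)(C)C)C(=O)[C@@H]([C@H]1O[Si](CC)(CC)CC)[C@H](OC)C=C2 | intermediate
23 | tert-butyl N-(1,6-dihydroxy-4-methoxy-9-oxobicyclo[3.3.1]non-2-en-7-yl)carbamate | CC(C)(C)OC(=O)N[C@H]1C[C@@]2(O)C(=O)[C@@H]([C@H]1O)[C@H](OC)C=C2 | intermediate
24 | (2E)-dodec-2-enoic acid | CCCCCCCCC/C=C/C(=O)O | starting material
25 | 7-ammonio-1,6-dihydroxy-4-methoxybicyclo[3.3.1]non-2-en-9-one trifluoroacetate | [NH3+][C@H]1C[C@@]2(O)C(=O)[C@@H]([C@H]1O)[C@H](OC)C=C2.[O-]C(=O)C(F)(F)F | intermediate (not isolated)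
26 | (2E)-N-(1,6-dihydroxy-4-methoxy-9-oxobicyclo[3.3.1]non-2-en-7-yl)dodec-2-enamide | CCCCCCCCC/C=C/C(=O)N[C@H]1C[C@@]2(O)C(=O)[C@@H]([C@H]1O)[C@H](OC)C=C2 | intermediate
27 | (2E)-N-[(1S,2S,3S,4S,5S,6R,7S)-2,3-epoxy-1,6-dihydroxy-4-methoxy-9-oxobicyclo[3.3.1]nonan-7-yl]dodec-2-enamide | CCCCCCCCC/C=C/C(=O)N[C@H]1C[C@@]2(O)C(=O)[C@@H]([C@H]1O)[C@H](OC)[C@@H]1O[C@@H]12 | target

Correction to step 3: the reagent line there should read only "tert-butyldimethylsilyl trifluoromethanesulfonate, CC(C)(C)[Si](C)(C)OS(=O)(=O)C(F)(F)F".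

**Summary**

Total step count: 14. Longest linear sequence: 14 steps (1 → 27); 5, 9 and 24 are commercial and enter in steps 3, 4 and 13.

**Steps most likely to fail**

Step 4 (Proposed new method). What may go wrong: capture of the second enol ether arm by another orthoformate-derived cation (double alkylation, oligomerization) outruns ring closure, or methanol is lost from the β-methoxy diketone during ketal hydrolysis. The fallback uses known reactions only, sets out from 8 and comes back to the route at 12. The enol ethers of 8 are hydrolysed (oxalic acid, wet THF) to the 3-silyloxypentane-2,4-dione F1. One methyl ketone is converted with LiN(SiMe3)2 (1 equiv) and Me3SiCl into the mono(trimethylsilyl enol ether) F2. F2 is alkylated with 9 under Me3SiOTf catalysis at −78 °C (Mukaiyama-type acetal alkylation) to the isolated β-keto dimethyl acetal F3. Kinetic enolization of the remaining methyl ketone gives the silyl enol ether F4, and TiCl4 at −78 °C closes ring B by an intramolecular Mukaiyama aldol-type addition to the acetal, again forming C3–C4 last, to give 12. F2 to F4 are mixtures at the carbinol carbon, which stops being stereogenic again in 12.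

Step 8. What may go wrong: over-reduction by divalent samarium (reduction or pinacol coupling of the aldehyde, reductive loss of the α-silyloxy group) or protonation of the enolate before C–C bond formation; the preceding double bromination may also erode the 4-OMe by ionization of the bis(silyl enol ether). The fallback sets out from 12 and comes back at 18, bypassing steps 5 to 8. Acetonide cleavage (p-TsOH, MeOH) gives the N-Boc amino alcohol F5, Dess–Martin oxidation gives the bromine-free keto aldehyde F6, and a conventional base-mediated intramolecular aldol (catalytic 1,8-diazabicyclo[5.4.0]undec-7-ene, CH2Cl2, −20 °C) closes ring A. Arm selection by the equatorial preference of the carbamate still applies, at the price of possible partial epimerization of the aldehyde α-carbon and of base-induced loss of methanol.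

Step 10. What may go wrong: β-elimination of the axial 4-methoxy group from the C2 enolate, or N-triflation of the carbamate anion. The fallback sets out from 19 and comes back at 22. The C2 ketone is reduced chemoselectively with LiBH(s-Bu)3 at −78 °C (the C9 carbonyl is shielded by the silyloxy-bearing C1 and the C5 bridgehead) to the C2 alcohol F7, and syn-dehydration with the Burgess reagent toward C3, the only carbon with β-hydrogens, gives the alkene 22.

**Further compounds**

F1 | step 4 | tert-butyl (4S)-4-{2-acetyl-2-[(tert-butyldimethylsilyl)oxy]-3-oxobutyl}-2,2-dimethyl-1,3-oxazolidine-3-carboxylate | CC(C)(C)OC(=O)N1[C@@H](CC(O[Si](C)(C)C(C)(C)C)(C(C)=O)C(C)=O)COC1(C)C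
F2 | step 4 | mono(trimethylsilyl enol ether) of F1 | CC(C)(C)OC(=O)N1[C@@H](CC(O[Si](C)(C)C(C)(C)C)(C(C)=O)C(=C)O[Si](C)(C)C)COC1(C)C
F3 | step 4 | β-keto dimethyl acetal (one arm extended to C(=O)CH2CH(OMe)2) | CC(C)(C)OC(=O)N1[C@@H](CC(O[Si](C)(C)C(C)(C)C)(C(C)=O)C(=O)CC(OC)OC)COC1(C)C
F4 | step 4 | trimethylsilyl enol ether of the methyl ketone of F3 | CC(C)(C)OC(=O)N1[C@@H](CC(O[Si](C)(C)C(C)(C)C)(C(=C)O[Si](C)(C)C)C(=O)CC(OC)OC)COC1(C)C
F5 | step 8 | tert-butyl N-[(2S)-1-{cis-1-[(tert-butyldimethylsilyl)oxy]-4-methoxy-2,6-dioxocyclohexyl}-3-hydroxypropan-2-yl]carbamate | CC(C)(C)OC(=O)N[C@@H](C[C@@]1(O[Si](C)(C)C(C)(C)C)C(=O)C[C@H](OC)CC1=O)CO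
F6 | step 8 | tert-butyl N-[(2S)-1-{cis-1-[(tert-butyldimethylsilyl)oxy]-4-methoxy-2,6-dioxocyclohexyl}-3-oxopropan-2-yl]carbamate | CC(C)(C)OC(=O)N[C@@H](C[C@@]1(O[Si](C)(C)C(C)(C)C)C(=O)C[C@H](OC)CC1=O)C=O
F7 | step 10 | C2 alcohol of 19 (either C2 epimer) | CC(C)(C)OC(=O)N[C@H]1C[C@@]2(O[Si](C)(C)C(C)(C)C)C(=O)[C@@H]([C@H]1O[Si](CC)(CC)CC)[C@H](OC)CC2O
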